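(The runs stem from a simulated flask with constants of no real substance; the scatter is artificial.)

| setting | maple | flask |
|---|---|---|
| Q | 0.050 M | 0.050 M |
| G | 1.1 equiv | 1.10 equiv |
| E | 0.1 mol% | 0.1 mol% |
| remark | the very flask that is asked about, followed so far |  |
| time |  | 25 h |

maple run (percent of the Q charged)

| time / h | J / % | L / % |
|---|---|---|
| 0.833 | 29 | 6 |
| 2.50 | 40 | 5 |
| 5.00 | 41 | 0 |
| 8.00 | 52 | 0 |
| 10.0 | 50 | 3 |

(each reading ± 2 percentage points)



- ratio of J to L at 8.0 min
- ratio of J to L at 2.0 h
- ratio of J to L at 25 h

Slowness is the first thing I read in maple, this same flask followed so far, where Q meets G over a trace of E: J creeps from 40 % at 2.50 h to 50 % at 10.0 h. Its last two readings average 51.0 %, and the G charged divided by that gives 2.16 G for each J. I take this as a reading of two: one G to make L, a second to turn L into J. My ceiling on J is therefore the G charged over two, 55.0 % of the Q charged, the ceiling. It is less than the Q charged, which makes G the limiting reagent for J.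

Now the flask in slow motion, as I reckon it. If L is the stepping stone, L has to form before J can, so at 8.0 min I put L ahead of J and the ratio under one. In the middle, L is passing on to J: the readings give 4.83 at 0.833 h and 8.00 at 2.50 h, so I take about the latter at 2.0 h. For the end, the last three L readings average 1.00 %, each with a scatter of 2 percentage points. The ceiling over that gives 55.0. Going round again, each L still holds one G that has not gone on to J, so I put J at 54.5 % and the ratio at 54.5, a soft figure.

The forecast says 4 (1.5 to 9), 7.5 (4.5 to 14) and 40 (12 to 200), warning of the last that “the denominator lies within the noise”. It differs from mine at the first time and the last.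

The flask gives 0.548, 14.2 and 37.3.

    Q + E → E + D (k = 3250 /M/min)
    G + E + D → E + L (k = 13800 /M²/min)
    G + L → J (k = 2.80 /M/min)
    2 Q → Z (k = 2.53 /M/min)
    L + E ⇌ X + E, rate k5*[E]*[L] forward; the back reaction follows from the equilibrium constant (K = 4.93, k = 846 /M/min)

By 2.99 min, half of the turnover of Q to D up to 25 h was done, and by 0.479 h half of that of D with G to L, while L took its second G to J, J drawing level with L at 0.217 h. By 2.50 h Q stood at 0 % and G at 17.5 % of its own charge, and at 25.0 h G stood at 0.317 % of its own charge, with J at 50.8 %, below the ceiling of 55.0 %. In the neighbour flask, the same but with 4.40 equiv of G, J ended at 60.3 % with 73 % of that G left, which is 2.00 G spent for each J.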